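Atom labels C1–C12 follow eremophilane numbering of the target (C3 O-angeloyl, C4 and C5 methyl-bearing, C10 ring-fusion CH, C6=C7–C8=O, C11 side-chain CH) and are used for open-chain precursors too. TBS = tert-butyldimethylsilyl; pin = pinacolato.

## The problem

Target 26 is a cis-fused decalin. Ring A (C1–C5, C10) is saturated and carries the (Z)-2-methylbut-2-enoyl (angeloyl) ester at C3 and methyl groups at C4 and C5. Ring B (C5–C10) holds the enone C6=C7–C8=O, whose α-carbon C7 bears the CH(CH3)CO2Me unit (C11). Four contiguous stereocentres (C3, C4, quaternary C5, C10) carry O, CH3, CH3 and H on one face of ring A; the fifth, C11, lies outside the rings. The C3/C4 pair can be made by acyclic stereocontrol and can then direct C5 and C10, whereas C11 is insulated from the ring stereocentres by the sp2 carbons C6 and C7 and must be set by a reagent or catalyst. The angelate isomerises to the tiglate under nucleophilic base, heat or reversible radical addition. The C11–H is α to an ester and allylic to the enone, so base can epimerise it or move the double bond to C7=C11. The enone also rules out hydride or dissolving-metal conditions late in the route. The enabling feature is that C6=C7–C8=O flanks the quaternary C5 while C8–C9–C10 is a saturated enone arm: ring B is a 4,4-disubstituted cyclohexa-2,5-dienone one arm of which has accepted a carbon at C10. Since C1 is a methylene on the chain that hangs from C5, the C1–C10 bond can be made by conjugate addition to a dienone with two identical arms, creating C5 and C10 in one event.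

## Retrosynthesis

**C7–C11 (26 ⇒ 24 + 25).** The side chain is cut first, to α-iodoenone 24 and racemic methyl 2-chloropropanoate (25). Putting it on earlier would make the two dienone arms different and would expose the labile C11–H to the amine and heat of the esterification. Made last, C11 sees no base afterwards. The forward step must set C11 by catalyst control and tolerate the angelate.

**C7–I, ester C–O and O–Si (24 ⇒ 23 ⇒ 20 + 21 ⇒ 19).** Iodide 24 comes from enone 23 by α-iodination, 23 from alcohol 20 and angelic acid (21), and 20 from silyl ether 19. The angelate cannot be carried earlier, because silyl or stannyl radicals and the enolate chemistry before ring closure would isomerise or cleave it. Iodination follows esterification so that the iodoenone is never heated with amine.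

**C1–C10 (19 ⇒ 18).** Ring A is opened at C1–C10 to give iodide 18. This is the only ring-A bond whose formation is a conjugate addition onto the existing enone system. Cutting C4–C5 or C5–C10 instead would require building the quaternary centre in the cyclisation. Precursor 18 is monocyclic, its ring has no stereocentre, and only C3 and C4 remain. The forward reaction must choose one of two diastereotopic enone arms.

**C–I and C=C (18 ⇒ 17 ⇒ 16 ⇒ 14).** The iodide is traced to alcohol 17 and bis-silyl ether 16, because a primary iodide would not survive the enolate steps. Dienone 16 is traced to cyclohexenone 14 by removing one ring double bond. Making the ring symmetric only at this stage means the quaternary carbon need not be controlled when it is built.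

**Ring construction (14 ⇒ 11 + 12).** The cyclohexenone is cut at the quaternary carbon–CH2 bond (Michael) and at the enone C=C (aldol condensation), giving α-branched aldehyde 11 and methyl vinyl ketone (12). Para-alkylative dearomatisation of a phenol cannot deliver a secondary alkyl group with two defined stereocentres, so annulation is preferred. The forward step must form a quaternary carbon beside a tertiary one.

**Oxidation level (11 ⇒ 10 ⇒ 8 ⇒ 7).** The aldehyde comes from alcohol 10, that from anti-Markovnikov hydration of the 1,1-disubstituted alkene 8, and 8 from silylation of homoallylic alcohol 7. The new centre next to the aldehyde needs no control.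

**C3–C4 (7 ⇒ 5 + 4).** Cutting C3–C4 gives achiral aldehyde 5 and (E)-allylboronate 4. One closed-transition-state addition sets both stereocentres and the absolute configuration. An anti-aldol would need several extra steps to turn its carbonyl into the isopropenyl group. The demand is geometrically pure 4 and catalyst control of the aldehyde face.

**Allylboronate (4 ⇒ 2 ⇒ 1).** The C–CH2 bond is cut by Matteson homologation to alkenylboronate 2, which is the syn-hydroboration product of but-2-yne (1). The symmetric alkyne removes any regiochemical issue and the syn addition fixes the geometry. Routes through π-allyl-metal intermediates risk syn/anti scrambling of the 1,2-dimethylallyl unit.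

## Roads not taken

**Alternative 1: hydroxyl-directed cyclopropane as a latent angular methyl.**
- Cut: the C5–methyl bond, with a temporary C4–CH2 bond.
- Key step: Simmons–Smith methylenation of the tetrasubstituted C4=C5 alkene of the octalin allylic alcohol A1, directed by the C3 hydroxyl, gives cyclopropane A2 on the hydroxyl face.
- Merits: A1 is an annulation product only a few steps from commodity ketones. Hydroxyl-directed delivery onto a hindered alkene face is highly predictable and places the future C5 methyl cis to the C3 oxygen, as required.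
- Weak points:
  - In A2 the C4 methyl is pushed to the face opposite the new carbon, so C4 must be reset later through a C3 ketone enolate.
  - Regioselective opening of the cyclopropane needs that C3 ketone, so C3 is oxidised and then reduced again with facial control.
  - C10 is set in the annulation, is epimerisable there, and gives no handle for absolute configuration.
  - Ring B arrives as a protected saturated ketone, so C6=C7 must be introduced regioselectively away from C9.
- Comparison: this road reaches the decalin faster and forms the quaternary centre with more certainty than a diastereotopic-arm choice. Against that, the chosen plan has absolute and relative configuration fixed by one catalytic step, no redox cycling at C3, and the enone delivered in place by the key step.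

**Alternative 2: masked o-benzoquinone cycloadduct opened by anionic oxy-Cope rearrangement.**
- Cut: C5–C6.
- Key step: the potassium alkoxide of the bicyclo[2.2.2]octene vinyl carbinol A3 rearranges [3,3], forming C5–C6, breaking the temporary C3–C8 bond and closing ring B to give the cis-fused octalone A4.
- Merits: the concerted rearrangement in a rigid bicycle gives the cis fusion and the quaternary methyl without any selectivity question, and A3 is assembled quickly by cycloaddition.
- Weak points:
  - A4 has a C3=C4 alkene. Hydroboration adds H and O syn, so the C3 oxygen ends trans to the C4 methyl; an inversion or an oxidation–reduction at C3 is unavoidable.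
  - The C9 ketal oxygen is superfluous and must be removed reductively.
  - Ring B is again a saturated ketone needing regioselective C6=C7 introduction.
  - The cycloaddition is racemic without an auxiliary.
- Comparison: it is better than the chosen plan in the certainty of the quaternary centre and ring fusion. The chosen plan sets against this a correct oxidation pattern with no corrective steps and built-in enantiocontrol.

**Alternative 3: furan as latent C3 carbinol in an intramolecular Diels–Alder reaction.**
- Cut: C3–C4 and C5–C10 together.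
- Key step: the 2-furyl ring and the tiglyl enone of A5 combine to give the 3,10-epoxy-bridged tricycle A6, closing ring A (as an oxanorbornene) and ring B at once.
- Merits: it is the most convergent option. Two rings form, the cis C4/C5 dimethyl relationship comes from the E alkene, and the C3 oxygen comes from the furan. A5 is a short linear assembly.
- Weak points:
  - Furan cycloadditions are reversible, and a trisubstituted dienophile forming a quaternary centre may leave the equilibrium unfavourable.
  - Only the remote C8 silyloxy group controls the face.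
  - The C10–O bond must afterwards be cleaved reductively with the correct C10–H configuration, and C1=C2 reduced.
  - Ring B oxygenation is transposed (C6 ketone, C8 oxygen) and has to be moved to C6=C7–C8=O.
- Comparison: in bond-forming economy (up to four stereocentres in one step) it surpasses the chosen plan. The chosen plan offers an irreversible, exergonic closure, no oxygen bridge to excise, and ring-B functionality that already matches the target.

Key step: step 11

Assumption (chemistry): compounds 1, 5, 12, 21 and 25 are purchased; the (R) acid in step 3 is chosen by analogy with its known Re-face preference for aldehydes and would be exchanged for its enantiomer if the sense proved opposite.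

## Route

Step 1
Reactants: 1 but-2-yne
Product: 2 (Z)-2-(but-2-en-2-yl)-4,4,5,5-tetramethyl-1,3,2-dioxaborolane
Conditions: pinacolborane, Cp2Zr(H)Cl (5 mol%), Et3N (10 mol%), neat, 60 °C, sealed vessel
Reagents that add atoms: pinacolborane (4,4,5,5-tetramethyl-1,3,2-dioxaborolane), CC1(C)OBOC1(C)C
Why: Zirconium-hydride-catalysed hydroboration of an internal alkyne adds H and B syn, so the two methyl groups end cis (Z descriptor); the symmetric alkyne leaves no regiochemical choice.

Step 2
Reactants: 2 (Z)-2-(but-2-en-2-yl)-4,4,5,5-tetramethyl-1,3,2-dioxaborolane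
Product: 4 (E)-4,4,5,5-tetramethyl-2-(2-methylbut-2-en-1-yl)-1,3,2-dioxaborolane, via lithium chloromethyl boronate complex 3 (not isolated)
Conditions: BrCH2Cl, n-BuLi, THF, −78 °C → rt
Reagents that add atoms: bromochloromethane, ClCBr (its CH2 stays in 4; its chlorine and the lithium of n-butyllithium, [Li]CCCC, are present only in intermediate 3)
Why: Matteson homologation: chloromethyllithium formed in the flask adds to boron, and 1,2-migration of the alkenyl group with loss of chloride inserts CH2 into the C–B bond with retention of alkene geometry, giving the allylboronate with the γ-methyl trans to CH2B (E).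

Step 3
Reactants: 5 3-[(tert-butyldimethylsilyl)oxy]propanal; 4 (E)-4,4,5,5-tetramethyl-2-(2-methylbut-2-en-1-yl)-1,3,2-dioxaborolane
Product: 7 (3S,4R)-1-[(tert-butyldimethylsilyl)oxy]-4,5-dimethylhex-5-en-3-ol, via pinacol borate ester 6 (not isolated)
Conditions: (R)-3,3'-bis(2,4,6-triisopropylphenyl)-1,1'-binaphthyl-2,2'-diyl hydrogen phosphate [(R)-TRIP] (5 mol%), 4 Å MS, toluene, −30 °C; aq. NaHCO3 work-up
Reagents that add atoms: none
Why: Chiral-phosphoric-acid-catalysed allylboration through a closed chair (Zimmerman–Traxler) transition state; the E γ-methyl gives the 3,4-anti pair, and the acid, bound to a boronate oxygen and the formyl hydrogen, is expected to direct attack to the Re face of the aldehyde, giving 3S and hence 4R.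

Step 4
Reactants: 7 (3S,4R)-1-[(tert-butyldimethylsilyl)oxy]-4,5-dimethylhex-5-en-3-ol
Product: 8 (3R,4S)-4,6-bis[(tert-butyldimethylsilyl)oxy]-2,3-dimethylhex-1-ene
Conditions: TBSOTf, 2,6-lutidine, CH2Cl2, −78 → 0 °C
Reagents that add atoms: tert-butyldimethylsilyl trifluoromethanesulfonate, CC(C)(C)[Si](C)(C)OS(=O)(=O)C(F)(F)F
Why: Silylation of the hindered secondary alcohol with the silyl triflate leaves the C–O bond and thus C3 untouched (the descriptors change only through renumbering); the bulky ether later acts as the equatorial anchor in step 11.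

Step 5
Reactants: 8 (3R,4S)-4,6-bis[(tert-butyldimethylsilyl)oxy]-2,3-dimethylhex-1-ene
Product: 10 (3R,4S)-4,6-bis[(tert-butyldimethylsilyl)oxy]-2,3-dimethylhexan-1-ol (both C2 epimers), via B-alkyl-9-BBN adduct 9 (not isolated)
Conditions: 9-BBN, THF, 0 °C → rt; then NaOH, H2O2, 0 °C → rt
Reagents that add atoms: hydrogen peroxide, OO (oxygen of the new hydroxyl); 9-borabicyclo[3.3.1]nonane, B1C2CCCC1CCC2 (present only in intermediate 9)
Why: Anti-Markovnikov hydroboration–oxidation of the 1,1-disubstituted alkene; the new centre at C2 (future C5) forms as a mixture, which is harmless because this carbon is enolised in step 7 and loses its stereogenicity in dienone 16.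

Step 6
Reactants: 10 (3R,4S)-4,6-bis[(tert-butyldimethylsilyl)oxy]-2,3-dimethylhexan-1-ol
Product: 11 (3R,4S)-4,6-bis[(tert-butyldimethylsilyl)oxy]-2,3-dimethylhexanal (both C2 epimers)
Conditions: Dess–Martin periodinane, CH2Cl2, 0 °C → rt
Reagents that add atoms: none
Why: Hypervalent-iodine oxidation of a primary alcohol to the aldehyde under neutral conditions that leave both silyl ethers intact; no fixed stereocentre is affected.

Step 7
Reactants: 11 (3R,4S)-4,6-bis[(tert-butyldimethylsilyl)oxy]-2,3-dimethylhexanal; 12 but-3-en-2-one (methyl vinyl ketone)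
Product: 14 4-[(2R,3S)-3,5-bis[(tert-butyldimethylsilyl)oxy]pentan-2-yl]-4-methylcyclohex-2-en-1-one (both C4 epimers), via keto-aldehyde 13 (not isolated)
Conditions: KOH (0.3 equiv), EtOH, 0 °C → rt
Reagents that add atoms: none
Why: Robinson-type annulation of an α-branched aldehyde: Michael addition of its enolate gives 13 with the quaternary carbon, and aldol condensation of the methyl ketone onto the aldehyde closes the 4,4-disubstituted cyclohexenone; both ring epimers are carried on because they converge in step 8, and C3/C4 of the chain are not enolisable.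

Step 8
Reactants: 14 4-[(2R,3S)-3,5-bis[(tert-butyldimethylsilyl)oxy]pentan-2-yl]-4-methylcyclohex-2-en-1-one
Product: 16 4-[(2R,3S)-3,5-bis[(tert-butyldimethylsilyl)oxy]pentan-2-yl]-4-methylcyclohexa-2,5-dien-1-one, via silyl dienol ether 15 (not isolated)
Conditions: LiN(iPr)2, THF, −78 °C; TMSCl; then Pd(OAc)2 (1.05 equiv), MeCN, rt
Reagents that add atoms: chlorotrimethylsilane, C[Si](C)(C)Cl (silyl group present only in intermediate 15)
Why: Saegusa–Ito dehydrogenation: kinetic α′-deprotonation and silylation give the cross-conjugated dienol ether, and divalent palladium converts it to the dienone by β-hydride elimination; the quaternary carbon now carries two identical arms, so the epimers of 14 become one compound.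

Step 9
Reactants: 16 4-[(2R,3S)-3,5-bis[(tert-butyldimethylsilyl)oxy]pentan-2-yl]-4-methylcyclohexa-2,5-dien-1-one
Product: 17 4-[(2R,3S)-3-[(tert-butyldimethylsilyl)oxy]-5-hydroxypentan-2-yl]-4-methylcyclohexa-2,5-dien-1-one
Conditions: HF·pyridine, pyridine, THF, 0 °C
Reagents that add atoms: none
Why: Buffered fluoride removes the unhindered primary silyl ether much faster than the secondary one, which is shielded by the adjacent branched carbon and the quaternary centre; the dienone is inert to these conditions.

Step 10
Reactants: 17 4-[(2R,3S)-3-[(tert-butyldimethylsilyl)oxy]-5-hydroxypentan-2-yl]-4-methylcyclohexa-2,5-dien-1-one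
Product: 18 4-[(2R,3S)-3-[(tert-butyldimethylsilyl)oxy]-5-iodopentan-2-yl]-4-methylcyclohexa-2,5-dien-1-one
Conditions: I2, PPh3, imidazole, CH2Cl2, 0 °C → rt
Reagents that add atoms: iodine, II
Why: Appel-type iodination: the alkoxyphosphonium ion of the primary alcohol is displaced by iodide (SN2 at a CH2, no stereocentre involved); the phosphine is pre-mixed with iodine so that none is free to add to the dienone.

Step 11
Reactants: 18 4-[(2R,3S)-3-[(tert-butyldimethylsilyl)oxy]-5-iodopentan-2-yl]-4-methylcyclohexa-2,5-dien-1-one
Product: 19 (4aR,5R,6S,8aR)-6-[(tert-butyldimethylsilyl)oxy]-4a,5-dimethyl-4a,5,6,7,8,8a-hexahydronaphthalen-2(1H)-one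
Conditions: (Me3Si)3SiH (1.2 equiv, syringe pump), AIBN (cat.), toluene (0.01 M), 80 °C
Reagents that add atoms: none
Why: The silyl radical abstracts iodine from 18 to give the nucleophilic primary C1 radical, which adds to the electron-poor β-carbon C10 of one enone arm; the α-keto radical at C9 then takes hydrogen from the silane and carries the chain. The closest known reaction type is the stannane- or silane-mediated Giese-type cyclisation of ω-haloalkyl chains onto 4,4-disubstituted cyclohexa-2,5-dienones. Ring A closes 6-exo-trig through a chair-like transition state; 7-endo attack at C9 is disfavoured by ring size and polarity. C10 is controlled by the tether: the chain leaves C5 on one face of the flat dienone and can reach C10 only from that face, so C1–C10 forms cis to C4–C5 and the ring fusion is cis. C5 is controlled by the choice of arm: in the chair the C5 methyl must be equatorial and the spectator arm (C6) axial, and attack on the desired arm then places the C3 silyloxy group equatorial and the C4 methyl axial and anti to C6, whereas the other arm would need an axial silyloxy group syn-diaxial to C6 and a C4 methyl gauche to both C5 substituents. The step therefore needs selectivity between the two diastereotopic arms, which the C3 and C4 stereocentres and the bulky silyl ether should secure, and ring closure faster than hydrogen transfer, which high dilution and slow silane addition secure.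

Step 12
Reactants: 19 (4aR,5R,6S,8aR)-6-[(tert-butyldimethylsilyl)oxy]-4a,5-dimethyl-4a,5,6,7,8,8a-hexahydronaphthalen-2(1H)-one
Product: 20 (4aR,5R,6S,8aR)-6-hydroxy-4a,5-dimethyl-4a,5,6,7,8,8a-hexahydronaphthalen-2(1H)-one
Conditions: HF·pyridine, THF, 0 °C → rt
Reagents that add atoms: none
Why: Fluoride cleavage of the secondary silyl ether under mildly acidic, non-basic conditions; the enone and all four stereocentres are untouched.

Step 13
Reactants: 20 (4aR,5R,6S,8aR)-6-hydroxy-4a,5-dimethyl-4a,5,6,7,8,8a-hexahydronaphthalen-2(1H)-one; 21 (Z)-2-methylbut-2-enoic acid (angelic acid)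
Product: 23 (1R,2S,4aR,8aR)-1,8a-dimethyl-6-oxo-1,2,3,4,4a,5,6,8a-octahydronaphthalen-2-yl (2Z)-2-methylbut-2-enoate, via mixed anhydride 22 (not isolated)
Conditions: 21, 2,4,6-trichlorobenzoyl chloride, Et3N, toluene, rt; then 20, toluene, 75 °C (no DMAP)
Reagents that add atoms: 2,4,6-trichlorobenzoyl chloride, O=C(Cl)c1c(Cl)cc(Cl)cc1Cl (aroyl group present only in intermediate 22)
Why: Yamaguchi esterification: the hindered aroyl carbonyl of 22 is not attacked, so the equatorial C3 alcohol is acylated at the angeloyl carbonyl with the C–O bond and thus C3 unchanged; omitting a nucleophilic pyridine catalyst avoids reversible conjugate addition to the activated acyl group and keeps the Z geometry.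

Step 14
Reactants: 23 (1R,2S,4aR,8aR)-1,8a-dimethyl-6-oxo-1,2,3,4,4a,5,6,8a-octahydronaphthalen-2-yl (2Z)-2-methylbut-2-enoate
Product: 24 (1R,2S,4aR,8aS)-7-iodo-1,8a-dimethyl-6-oxo-1,2,3,4,4a,5,6,8a-octahydronaphthalen-2-yl (2Z)-2-methylbut-2-enoate
Conditions: I2, pyridine/CH2Cl2 (1:1), 0 °C → rt, dark
Reagents that add atoms: iodine, II
Why: Johnson α-iodination: reversible conjugate addition of pyridine at C6, iodination of the enolate at C7 and loss of pyridine restore the enone; the angelate cannot react this way because its α-carbon has no hydrogen, and no stereocentre changes (the C5 descriptor switches from R to S only because iodine alters a CIP priority).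

Step 15
Reactants: 24 (1R,2S,4aR,8aS)-7-iodo-1,8a-dimethyl-6-oxo-1,2,3,4,4a,5,6,8a-octahydronaphthalen-2-yl (2Z)-2-methylbut-2-enoate; 25 methyl 2-chloropropanoate (racemic)
Product: 26 methyl (2R)-2-[(4aR,7S,8R,8aR)-8,8a-dimethyl-7-{[(2Z)-2-methylbut-2-enoyl]oxy}-3-oxo-3,4,4a,5,6,7,8,8a-octahydronaphthalen-2-yl]propanoate
Conditions: NiBr2·diglyme (10 mol%), (4S,4'S)-4,4'-diisopropyl-4,4',5,5'-tetrahydro-2,2'-bioxazole (12 mol%; ligand enantiomer to be fixed on a model iodoenone so that C11 is R), Mn powder (3 equiv), TMSCl (cat.), DMA, 0 °C → rt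
Reagents that add atoms: none
Why: Proposed new method: zerovalent nickel inserts into the C7–I bond, the α-ester radical formed from racemic 25 by halogen abstraction is captured by the alkenylnickel species, and reductive elimination from the chiral trivalent nickel complex forms C7–C11 enantioconvergently while manganese returns nickel to its low-valent state; C11 is set by the ligand because the nearest ring stereocentre (C5) is too remote to bias it, and the closest known reaction types are the nickel-catalysed asymmetric reductive cross-couplings of aryl iodides with α-chloroesters and of alkenyl bromides with benzylic chlorides.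

## Compound list

1 | but-2-yne | CC#CC | starting material
2 | (Z)-2-(but-2-en-2-yl)-4,4,5,5-tetramethyl-1,3,2-dioxaborolane | C/C=C(\C)B1OC(C)(C)C(C)(C)O1 | intermediate
3 | lithium (Z)-(but-2-en-2-yl)(chloromethyl)(pinacolato)borate (formed in the flask) | [Li+].C/C=C(\C)[B-]1(CCl)OC(C)(C)C(C)(C)O1 | intermediate
4 | (E)-4,4,5,5-tetramethyl-2-(2-methylbut-2-en-1-yl)-1,3,2-dioxaborolane | C/C=C(\C)CB1OC(C)(C)C(C)(C)O1 | intermediate
5 | 3-[(tert-butyldimethylsilyl)oxy]propanal | CC(C)(C)[Si](C)(C)OCCC=O | starting material
6 | 2-{[(3S,4R)-1-[(tert-butyldimethylsilyl)oxy]-4,5-dimethylhex-5-en-3-yl]oxy}-4,4,5,5-tetramethyl-1,3,2-dioxaborolane (formed in the flask) | CC(C)(C)[Si](C)(C)OCC[C@H](OB1OC(C)(C)C(C)(C)O1)[C@H](C)C(C)=C | intermediate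
7 | (3S,4R)-1-[(tert-butyldimethylsilyl)oxy]-4,5-dimethylhex-5-en-3-ol | CC(C)(C)[Si](C)(C)OCC[C@H](O)[C@H](C)C(C)=C | intermediate
8 | (3R,4S)-4,6-bis[(tert-butyldimethylsilyl)oxy]-2,3-dimethylhex-1-ene | CC(C)(C)[Si](C)(C)OCC[C@H](O[Si](C)(C)C(C)(C)C)[C@H](C)C(C)=C | intermediate
9 | 9-[(3R,4S)-4,6-bis[(tert-butyldimethylsilyl)oxy]-2,3-dimethylhexyl]-9-borabicyclo[3.3.1]nonane, both C2 epimers (formed in the flask) | CC(C)(C)[Si](C)(C)OCC[C@H](O[Si](C)(C)C(C)(C)C)[C@H](C)C(C)CB1C2CCCC1CCC2 | intermediate
10 | (3R,4S)-4,6-bis[(tert-butyldimethylsilyl)oxy]-2,3-dimethylhexan-1-ol, both C2 epimers | CC(C)(C)[Si](C)(C)OCC[C@H](O[Si](C)(C)C(C)(C)C)[C@H](C)C(C)CO | intermediate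
11 | (3R,4S)-4,6-bis[(tert-butyldimethylsilyl)oxy]-2,3-dimethylhexanal, both C2 epimers | CC(C)(C)[Si](C)(C)OCC[C@H](O[Si](C)(C)C(C)(C)C)[C@H](C)C(C)C=O | intermediate
12 | but-3-en-2-one (methyl vinyl ketone) | CC(=O)C=C | starting material
13 | 2-[(2R,3S)-3,5-bis[(tert-butyldimethylsilyl)oxy]pentan-2-yl]-2-methyl-5-oxohexanal, both C2 epimers (formed in the flask) | CC(C)(C)[Si](C)(C)OCC[C@H](O[Si](C)(C)C(C)(C)C)[C@H](C)C(C)(C=O)CCC(C)=O | intermediate
14 | 4-[(2R,3S)-3,5-bis[(tert-butyldimethylsilyl)oxy]pentan-2-yl]-4-methylcyclohex-2-en-1-one, both C4 epimers | CC(C)(C)[Si](C)(C)OCC[C@H](O[Si](C)(C)C(C)(C)C)[C@H](C)C1(C)CCC(=O)C=C1 | intermediate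
15 | {[4-[(2R,3S)-3,5-bis[(tert-butyldimethylsilyl)oxy]pentan-2-yl]-4-methylcyclohexa-1,5-dien-1-yl]oxy}trimethylsilane, both C4 epimers (formed in the flask) | CC(C)(C)[Si](C)(C)OCC[C@H](O[Si](C)(C)C(C)(C)C)[C@H](C)C1(C)CC=C(O[Si](C)(C)C)C=C1 | intermediate
16 | 4-[(2R,3S)-3,5-bis[(tert-butyldimethylsilyl)oxy]pentan-2-yl]-4-methylcyclohexa-2,5-dien-1-one | CC(C)(C)[Si](C)(C)OCC[C@H](O[Si](C)(C)C(C)(C)C)[C@H](C)C1(C)C=CC(=O)C=C1 | intermediate
17 | 4-[(2R,3S)-3-[(tert-butyldimethylsilyl)oxy]-5-hydroxypentan-2-yl]-4-methylcyclohexa-2,5-dien-1-one | OCC[C@H](O[Si](C)(C)C(C)(C)C)[C@H](C)C1(C)C=CC(=O)C=C1 | intermediate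
18 | 4-[(2R,3S)-3-[(tert-butyldimethylsilyl)oxy]-5-iodopentan-2-yl]-4-methylcyclohexa-2,5-dien-1-one | ICC[C@H](O[Si](C)(C)C(C)(C)C)[C@H](C)C1(C)C=CC(=O)C=C1 | intermediate
19 | (4aR,5R,6S,8aR)-6-[(tert-butyldimethylsilyl)oxy]-4a,5-dimethyl-4a,5,6,7,8,8a-hexahydronaphthalen-2(1H)-one | CC(C)(C)[Si](C)(C)O[C@H]1CC[C@@H]2CC(=O)C=C[C@]2(C)[C@H]1C | intermediate
20 | (4aR,5R,6S,8aR)-6-hydroxy-4a,5-dimethyl-4a,5,6,7,8,8a-hexahydronaphthalen-2(1H)-one | O[C@H]1CC[C@@H]2CC(=O)C=C[C@]2(C)[C@H]1C | intermediate
21 | (Z)-2-methylbut-2-enoic acid (angelic acid) | C/C=C(/C)C(=O)O | starting material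
22 | (Z)-2-methylbut-2-enoic 2,4,6-trichlorobenzoic anhydride (formed in the flask) | C/C=C(/C)C(=O)OC(=O)c1c(Cl)cc(Cl)cc1Cl | intermediate
23 | (1R,2S,4aR,8aR)-1,8a-dimethyl-6-oxo-1,2,3,4,4a,5,6,8a-octahydronaphthalen-2-yl (2Z)-2-methylbut-2-enoate | C/C=C(/C)C(=O)O[C@H]1CC[C@@H]2CC(=O)C=C[C@]2(C)[C@H]1C | intermediate
24 | (1R,2S,4aR,8aS)-7-iodo-1,8a-dimethyl-6-oxo-1,2,3,4,4a,5,6,8a-octahydronaphthalen-2-yl (2Z)-2-methylbut-2-enoate | C/C=C(/C)C(=O)O[C@H]1CC[C@@H]2CC(=O)C(I)=C[C@]2(C)[C@H]1C | intermediate
25 | methyl 2-chloropropanoate (racemic) | COC(=O)C(C)Cl | starting material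
26 | methyl (2R)-2-[(4aR,7S,8R,8aR)-8,8a-dimethyl-7-{[(2Z)-2-methylbut-2-enoyl]oxy}-3-oxo-3,4,4a,5,6,7,8,8a-octahydronaphthalen-2-yl]propanoate (3S,4R,5R,10R,11R in eremophilane numbering) | C/C=C(/C)C(=O)O[C@H]1CC[C@@H]2CC(=O)C([C@@H](C)C(=O)OC)=C[C@]2(C)[C@H]1C | target

## Step count and least certain steps

Total: 15 steps. Longest linear sequence: 15 steps from but-2-yne (1); 13 steps from aldehyde 5.

**Step 15 (Proposed new method).** Protodeiodination or reductive dimerisation of the iodoenone may outrun cross-coupling, and enantiofacial discrimination at C11 may be weak, because the alkenyl partner is an electron-poor α-halo enone with a neopentyl β-carbon and lies outside the known scope. Slow epimerisation of the product on the manganese salts is a second concern. Fallback (known chemistry), setting out from 24: palladium-catalysed Negishi coupling (Pd(PPh3)4, THF/DMF, 40 °C) with the zinc enolate bromo(1-methoxy-1-oxopropan-2-yl)zinc F1, made from methyl 2-bromopropanoate and zinc dust. This gives 26 together with its C11 epimer, methyl (2S)-2-[(4aR,7S,8R,8aR)-8,8a-dimethyl-7-{[(2Z)-2-methylbut-2-enoyl]oxy}-3-oxo-3,4,4a,5,6,7,8,8a-octahydronaphthalen-2-yl]propanoate F2. The two are separated by chromatography, and F2 is re-equilibrated with DBU and recycled, so the fallback returns to the route at 26.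

**Step 11 (key step).** Poor selectivity between the two enone arms would give the cis-decalin epimeric at C5 and C10. The energy difference rests on conformational preferences of one silyloxy and one methyl group at 80 °C. Hydrogen transfer to the primary radical before ring closure and silyl-radical reduction of the dienone are the other losses. Fallback, setting out from 18: zinc insertion (Zn dust, LiCl, THF) gives the alkylzinc iodide {(3S,4R)-3-[(tert-butyldimethylsilyl)oxy]-4-(1-methyl-4-oxocyclohexa-2,5-dien-1-yl)pentyl}zinc iodide F3. A copper-catalysed intramolecular conjugate addition (Cu(OTf)2, chiral phosphoramidite ligand matched to the substrate bias, TMSCl, THF, −30 °C) then lets the ligand choose the arm. The first-formed trimethylsilyl dienol ether of 19, F4, is hydrolysed on work-up, returning to the route at 19.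

**Step 3.** Enantioselectivity of the acid-catalysed allylboration may be only moderate with an unbranched aliphatic aldehyde and a β,γ-disubstituted allylboronate, and uncatalysed background addition would give racemic anti product. Fallback, setting out from 4: diethanolamine gives the crystalline (E)-2-(2-methylbut-2-en-1-yl)-1,3,6,2-dioxazaborocane F5. Exchange with diisopropyl (S,S)-tartrate then gives the tartrate allylboronate diisopropyl (4S,5S)-2-[(E)-2-methylbut-2-en-1-yl]-1,3,2-dioxaborolane-4,5-dicarboxylate F6. F6 adds to 5 (toluene, 4 Å MS, −78 °C) under stoichiometric reagent control through the same chair. Hydrolysis of the first-formed tartrate borate of 7, F7, returns to the route at 7.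

**Step 7.** Michael addition at the doubly branched α-carbon may be slow, so that polymerisation of the vinyl ketone and self-condensation of the aldehyde compete. Hydroxide may also erode the primary silyl ether. Fallback, setting out from 11: condensation with cyclohexylamine gives the N-cyclohexyl imine of 11, F8. Deprotonation (LiN(iPr)2, THF, −78 °C) and C-alkylation of the metalloenamine with 2-(2-iodoethyl)-2-methyl-1,3-dioxolane give the alkylated imine ketal F9. Aqueous oxalic acid, then PPTS in wet acetone, release aldehyde and ketone to give 13, which is closed with KOH in MeOH, returning to the route at 14.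

**Step 13.** The angeloyl unit may isomerise to the tiglate in the activated acyl species at 75 °C, and acylation of the alcohol beside the axial C4 methyl may be sluggish. Fallback, setting out from 20: acylation with 2-[bis(2,2,2-trifluoroethoxy)phosphoryl]propanoic acid (DCC, DMAP, CH2Cl2) gives the phosphonate ester (1R,2S,4aR,8aR)-1,8a-dimethyl-6-oxo-1,2,3,4,4a,5,6,8a-octahydronaphthalen-2-yl 2-[bis(2,2,2-trifluoroethoxy)phosphoryl]propanoate F10. Still–Gennari olefination with acetaldehyde (KN(SiMe3)2, 18-crown-6, THF, −78 °C) then builds the Z-trisubstituted alkene on the ester, returning to the route at 23.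

## Further compounds

F1 | step 15 | bromo(1-methoxy-1-oxopropan-2-yl)zinc | COC(=O)C(C)[Zn]Br
F2 | step 15 | methyl (2S)-2-[(4aR,7S,8R,8aR)-8,8a-dimethyl-7-{[(2Z)-2-methylbut-2-enoyl]oxy}-3-oxo-3,4,4a,5,6,7,8,8a-octahydronaphthalen-2-yl]propanoate (C11 epimer of 26) | C/C=C(/C)C(=O)O[C@H]1CC[C@@H]2CC(=O)C([C@H](C)C(=O)OC)=C[C@]2(C)[C@H]1C
F3 | step 11 | {(3S,4R)-3-[(tert-butyldimethylsilyl)oxy]-4-(1-methyl-4-oxocyclohexa-2,5-dien-1-yl)pentyl}zinc iodide | I[Zn]CC[C@H](O[Si](C)(C)C(C)(C)C)[C@H](C)C1(C)C=CC(=O)C=C1
F4 | step 11 | tert-butyldimethylsilyl ether of 19 as its C8 trimethylsilyl dienol ether (C8=C9 and C6=C7 double bonds; ring stereocentres as in 19) | CC(C)(C)[Si](C)(C)O[C@H]1CC[C@@H]2C=C(O[Si](C)(C)C)C=C[C@]2(C)[C@H]1C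
F5 | step 3 | (E)-2-(2-methylbut-2-en-1-yl)-1,3,6,2-dioxazaborocane | C/C=C(\C)CB1OCCNCCO1
F6 | step 3 | diisopropyl (4S,5S)-2-[(E)-2-methylbut-2-en-1-yl]-1,3,2-dioxaborolane-4,5-dicarboxylate | C/C=C(\C)CB1O[C@H](C(=O)OC(C)C)[C@@H](C(=O)OC(C)C)O1
F7 | step 3 | diisopropyl (4S,5S)-2-{[(3S,4R)-1-[(tert-butyldimethylsilyl)oxy]-4,5-dimethylhex-5-en-3-yl]oxy}-1,3,2-dioxaborolane-4,5-dicarboxylate | CC(=C)[C@@H](C)[C@H](CCO[Si](C)(C)C(C)(C)C)OB1O[C@H](C(=O)OC(C)C)[C@@H](C(=O)OC(C)C)O1
F8 | step 7 | N-cyclohexyl imine of (3R,4S)-4,6-bis[(tert-butyldimethylsilyl)oxy]-2,3-dimethylhexanal | CC(C)(C)[Si](C)(C)OCC[C@H](O[Si](C)(C)C(C)(C)C)[C@H](C)C(C)C=NC1CCCCC1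
F9 | step 7 | N-cyclohexyl imine of 2-[(2R,3S)-3,5-bis[(tert-butyldimethylsilyl)oxy]pentan-2-yl]-2-methyl-4-(2-methyl-1,3-dioxolan-2-yl)butanal | CC(C)(C)[Si](C)(C)OCC[C@H](O[Si](C)(C)C(C)(C)C)[C@H](C)C(C)(CCC1(C)OCCO1)C=NC1CCCCC1
F10 | step 13 | (1R,2S,4aR,8aR)-1,8a-dimethyl-6-oxo-1,2,3,4,4a,5,6,8a-octahydronaphthalen-2-yl 2-[bis(2,2,2-trifluoroethoxy)phosphoryl]propanoate | CC(C(=O)O[C@H]1CC[C@@H]2CC(=O)C=C[C@]2(C)[C@H]1C)P(=O)(OCC(F)(F)F)OCC(F)(F)F
A1 | alternative 1 | (6'S,8a'R)-5'-methyl-3',4',6',7',8',8a'-hexahydro-1'H-spiro[1,3-dioxolane-2,2'-naphthalen]-6'-ol (octalin allylic alcohol, C4=C5 alkene, C8 ketal) | O[C@H]1CC[C@@H]2CC3(OCCO3)CCC2=C1C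
A2 | alternative 1 | 4,5-methano adduct of A1 (cyclopropane C4–CH2–C5 on the hydroxyl face) | O[C@H]1CC[C@@H]2CC3(OCCO3)CC[C@@]24C[C@@]14C
A3 | alternative 2 | 2-ethenyl-3,3-dimethoxy-5,6-dimethylbicyclo[2.2.2]oct-5-en-2-ol (ethenyl group syn to the C5=C6 bridge) | C=C[C@]1(O)C(OC)(OC)[C@H]2CC[C@@H]1C(C)=C2C
A4 | alternative 2 | cis-fused 1,1-dimethoxy-4a,5-dimethyl-3,4,4a,7,8,8a-hexahydronaphthalen-2(1H)-one | O=C1CC[C@]2(C)C(C)=CCC[C@@H]2C1(OC)OC
A5 | alternative 3 | (2E,6R)-6-[(tert-butyldimethylsilyl)oxy]-7-(furan-2-yl)-3-methylhept-2-en-4-one | C/C=C(\C)C(=O)C[C@H](O[Si](C)(C)C(C)(C)C)Cc1ccco1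
A6 | alternative 3 | 3,10-epoxy-bridged tricyclic cycloadduct of A5 (C6 ketone, C8 silyl ether, C1=C2 alkene) | C[C@H]1[C@H]2C=C[C@@]3(O2)C[C@@H](O[Si](C)(C)C(C)(C)C)CC(=O)[C@]13C
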